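Early in a flask, you can read its pace as a lifetime and then count lifetimes.

| flask | J | E | L | time |
|---|---|---|---|---|
| eta | 0.250 M | 0.250 M | 0.00500 M |  |
| epsilon | 0.250 M | 0.250 M | 0.00750 M |  |
| gamma | 0.0830 M | 0.500 M | 0.00500 M | 69 min |

- eta run (time / min: [J] / M): 14: 0.2084; 28: 0.1774; 41: 0.1539; 55: 0.1347; 69: 0.1178
- epsilon run (time / min: [J] / M): 14: 0.1990; 28: 0.1634; 41: 0.1401; 55: 0.1164; 69: 0.1021

(scatter of a reading: 8 × 10⁻⁴ M)

- apparent order in [L] of the starting rate, round the charge of the eta run (the rate where two percent of its J have turned into X)
- J in the gamma run at 69 min, as a share of the J charged

- Overall: J + E -> X, with L as catalyst.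
- Constant volume, constant temperature.
- A reading of a species includes what of it is bound.
- An order is taken over about fifteen percent of the charge, up and down.

At 14 min, the eta run holds 83.4% of its J. So 76.9 min is its early lifetime of J, the time of the first reading over the log of charge over reading. Time asked over lifetime counts the lifetimes spent, and the J left is the exponential of minus that count, provided the lifetime holds.

Now climb the ladder, from short to long. The gamma run comes first, on my own reckoning. J is the limiting reagent there, and E can lose at most 16.6% of its charge, so I treat J as a pseudo-first-order species. Both earlier runs charge J and E alike, so they can't separate the two. A rate of the first power in each of J and E is therefore my bet, not a reading. It gives gamma a lifetime of 38.5 min.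

The next rung is the epsilon run, whose first reading gives 61.4 min, longer than gamma's. Then comes the eta run's 76.9 min, longer again. Over its last interval, the eta run has stretched to 104 min.

So, on my reckoning, 69 min in the gamma run counts 1.79 lifetimes, which gives an estimate of 16.6% of its J left. The two early lifetimes read as an order in L of 0.557.

The forecast puts the order in L at 0.6 (0.45 to 0.8) and the J left in the gamma run at 12% (3% to 30%): “The gamma run cannot be pinned down because J and E were never varied separately.” My share stands above its 12%.

The gamma run leaves 16.2% of its J at 69 min, and the apparent order in L of the starting rate, round the charge of the eta run, is 0.80.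

    L + J ⇌ LJ, settled at all times (5.920 L mol⁻¹)
    LJ + E → X + L + Z (4.494 L mol⁻¹ min⁻¹)
    2 J → Ky (0.006960 L mol⁻¹ min⁻¹)
    2 L ⇌ L2, settled at all times (253.0 L mol⁻¹)

That share is 1.82 lifetimes in the gamma run. Near the start, the epsilon run makes X at 1.4 times the rate of the eta run. Count J as going at the pace of X, divide 76.9 min by that ratio, and the epsilon run's early lifetime of J comes to 56.0 min, where its first reading of J gave 61.4 min.

All runs come from a simulation for an exercise; the scatter is artificial.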